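## Retrosynthetic overview

1. The dihydropyran ring is the only ring formed and is closed last: the O1–C2 bond comes from an intramolecular Mitsunobu etherification of phenol-carbinol 9, with inversion, so (R)-9 gives (2S)-10.
2. The C2 stereocentre comes from asymmetric transfer hydrogenation of aryl ketone 8.
3. Ketone 8 comes from chalcone 6 by one-pot hydrogenation of the C=C bond and O-debenzylation.
4. The key C–C bond (C3–C4 of the flavan) is made by a Claisen–Schmidt aldol condensation of 3,4,5-trimethoxyacetophenone 4 with aldehyde 3.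
5. Aldehyde 3 comes from 2,3,4-trimethoxybenzaldehyde 1 by chelation-controlled 2-O-demethylation and benzylation; both benzene rings are bought.

Assumption: bulk 2,3,4-trimethoxybenzaldehyde and 3,4,5-trimethoxyacetophenone are taken as the cheap commercial inputs; 2 can also be bought, which would save step 1.

## Route

Step 1
Reactants: 1 2,3,4-trimethoxybenzaldehyde
Product: 2 2-hydroxy-3,4-dimethoxybenzaldehyde
Conditions: BCl3 (1.1 equiv, 1 M in CH2Cl2), CH2Cl2, 0 °C to rt, 3 h; then ice-water
Reagents that add atoms: none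
Why: Chelation-controlled Lewis-acid ether cleavage: BCl3 is held between the aldehyde oxygen and the ortho (C2) methoxy oxygen, so only that methyl ether is dealkylated, and 1.1 equiv at or below rt leaves the 3- and 4-OMe groups intact.

Step 2
Reactants: 2 2-hydroxy-3,4-dimethoxybenzaldehyde
Product: 3 2-(benzyloxy)-3,4-dimethoxybenzaldehyde
Conditions: BnBr (1.2 equiv), K2CO3 (2 equiv), DMF, 60 °C
Reagents that add atoms: benzyl bromide, BrCc1ccccc1
Why: Williamson ether synthesis (phenoxide SN2 on benzyl bromide); capping the phenol prevents a phenoxide from deactivating the aldehyde in the aldol step, and the benzyl group is removed later in the same pot as the alkene reduction.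

Step 3
Reactants: 3 2-(benzyloxy)-3,4-dimethoxybenzaldehyde; 4 1-(3,4,5-trimethoxyphenyl)ethan-1-one (3,4,5-trimethoxyacetophenone)
Product: 6 (E)-3-[2-(benzyloxy)-3,4-dimethoxyphenyl]-1-(3,4,5-trimethoxyphenyl)prop-2-en-1-one, via aldol adduct 5 (not isolated)
Conditions: KOH (50% aq.), EtOH, rt, 24–48 h
Reagents that add atoms: none
Why: Claisen–Schmidt (crossed aldol) condensation: the aldehyde cannot enolise, the methyl ketone is the only enolate source, and E1cB dehydration of the β-hydroxy ketone to the conjugated (E)-enone drives the reaction to completion.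

Step 4
Reactants: 6 (E)-3-[2-(benzyloxy)-3,4-dimethoxyphenyl]-1-(3,4,5-trimethoxyphenyl)prop-2-en-1-one
Product: 8 3-(2-hydroxy-3,4-dimethoxyphenyl)-1-(3,4,5-trimethoxyphenyl)propan-1-one, via saturated benzyl ether ketone 7 (not isolated)
Conditions: H2 (1 atm), 10% Pd/C, EtOAc, rt; stopped after uptake of 2 equiv H2 (TLC)
Reagents that add atoms: none
Why: Heterogeneous catalytic hydrogenation saturates the enone C=C first and then hydrogenolyses the aryl benzyl ether, while the electron-rich aryl ketone is reduced much more slowly in neutral EtOAc.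

Step 5
Reactants: 8 3-(2-hydroxy-3,4-dimethoxyphenyl)-1-(3,4,5-trimethoxyphenyl)propan-1-one
Product: 9 (1R)-3-(2-hydroxy-3,4-dimethoxyphenyl)-1-(3,4,5-trimethoxyphenyl)propan-1-ol
Conditions: RuCl(p-cymene)[(R,R)-TsDPEN] (1 mol%), HCO2H/Et3N (5:2), DMF, 40 °C, 24 h; ee checked by chiral HPLC, recrystallised if needed
Reagents that add atoms: none
Why: Noyori–Ikariya asymmetric transfer hydrogenation: as with acetophenone, the aryl group sits under the η6-arene in the outer-sphere six-membered transition state, so the (R,R)-catalyst delivers hydride to the Si face and sets the (R)-carbinol, irreversibly because CO2 is lost; the remote free phenol is tolerated in the acidic medium.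

Step 6
Reactants: 9 (1R)-3-(2-hydroxy-3,4-dimethoxyphenyl)-1-(3,4,5-trimethoxyphenyl)propan-1-ol
Product: 10 (2S)-7,8,3',4',5'-pentamethoxyflavan [(2S)-7,8-dimethoxy-2-(3,4,5-trimethoxyphenyl)chromane]
Conditions: PPh3 (1.5 equiv), DIAD (1.5 equiv, added dropwise), THF, 0 °C to rt
Reagents that add atoms: none
Why: Intramolecular Mitsunobu etherification: the carbinol is activated as an alkoxyphosphonium ion and displaced by the phenoxide (pKa about 10) in a 6-exo-tet SN2 with inversion, so (R)-9 gives the (2S)-flavan; the 3,4,5-trimethoxyphenyl group stabilises a benzylic cation only weakly, which keeps SN1 leakage low.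

## Compound list

1 | 2,3,4-trimethoxybenzaldehyde | COc1ccc(C=O)c(OC)c1OC | starting material
2 | 2-hydroxy-3,4-dimethoxybenzaldehyde | COc1ccc(C=O)c(O)c1OC | intermediate
3 | 2-(benzyloxy)-3,4-dimethoxybenzaldehyde | COc1ccc(C=O)c(OCc2ccccc2)c1OC | intermediate
4 | 1-(3,4,5-trimethoxyphenyl)ethan-1-one (3,4,5-trimethoxyacetophenone) | COc1cc(C(C)=O)cc(OC)c1OC | starting material
5 | 3-[2-(benzyloxy)-3,4-dimethoxyphenyl]-3-hydroxy-1-(3,4,5-trimethoxyphenyl)propan-1-one (racemic aldol adduct, not isolated) | COc1cc(C(=O)CC(O)c2ccc(OC)c(OC)c2OCc3ccccc3)cc(OC)c1OC | intermediate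
6 | (E)-3-[2-(benzyloxy)-3,4-dimethoxyphenyl]-1-(3,4,5-trimethoxyphenyl)prop-2-en-1-one | COc1cc(C(=O)/C=C/c2ccc(OC)c(OC)c2OCc3ccccc3)cc(OC)c1OC | intermediate
7 | 3-[2-(benzyloxy)-3,4-dimethoxyphenyl]-1-(3,4,5-trimethoxyphenyl)propan-1-one (not isolated) | COc1cc(C(=O)CCc2ccc(OC)c(OC)c2OCc3ccccc3)cc(OC)c1OC | intermediate
8 | 3-(2-hydroxy-3,4-dimethoxyphenyl)-1-(3,4,5-trimethoxyphenyl)propan-1-one | COc1cc(C(=O)CCc2ccc(OC)c(OC)c2O)cc(OC)c1OC | intermediate
9 | (1R)-3-(2-hydroxy-3,4-dimethoxyphenyl)-1-(3,4,5-trimethoxyphenyl)propan-1-ol | COc1cc([C@H](O)CCc2ccc(OC)c(OC)c2O)cc(OC)c1OC | intermediate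
10 | (2S)-7,8,3',4',5'-pentamethoxyflavan | COc1cc([C@@H]2CCc3ccc(OC)c(OC)c3O2)cc(OC)c1OC | target

## Summary

Total step count: 6.
Longest linear sequence: 6 steps (1 → 2 → 3 → 6 → 8 → 9 → 10); 4 enters at step 3.

## Steps most likely to fail, with fallbacks

**Step 4 (one-pot C=C hydrogenation and debenzylation).** The unpoisoned Pd catalyst needed for O-debenzylation can also over-reduce the aryl ketone. The fallback changes the order of events so that no ketone is present when Pd/C is used; it sets out from 6 and comes back at 9. Chalcone 6 is hydrogenated with Wilkinson's catalyst (H2, RhCl(PPh3)3 5 mol%, benzene/EtOH, rt), which reduces only the C=C bond and leaves both the ketone and the benzyl ether, giving 7, now isolated. Ketone 7 is reduced under the step 5 conditions (RuCl(p-cymene)[(R,R)-TsDPEN], HCO2H/Et3N) to (1R)-3-[2-(benzyloxy)-3,4-dimethoxyphenyl]-1-(3,4,5-trimethoxyphenyl)propan-1-ol F1. Neutral hydrogenolysis (H2, Pd/C, EtOAc, rt, monitored) then removes the aryl benzyl ether, which cleaves much faster than an unactivated secondary benzylic alcohol, and delivers 9.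

**Step 5 (asymmetric transfer hydrogenation of the free-phenol ketone).** The electron-rich ketone may react slowly or with insufficient ee. The fallback masks the phenol and uses a different reduction manifold; it sets out from 8 and comes back at 9. Phenol 8 is silylated (TBSCl, imidazole, DMF, rt) to 3-[2-(tert-butyldimethylsilyloxy)-3,4-dimethoxyphenyl]-1-(3,4,5-trimethoxyphenyl)propan-1-one F2. Corey–Bakshi–Shibata reduction ((S)-Me-CBS 10 mol%, BH3·SMe2, THF, −20 °C), with the aryl group as the large substituent, gives (1R)-3-[2-(tert-butyldimethylsilyloxy)-3,4-dimethoxyphenyl]-1-(3,4,5-trimethoxyphenyl)propan-1-ol F3. TBAF (THF, 0 °C) removes the silyl ether and returns 9.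

**Step 6 (Mitsunobu ring closure), the most critical step.** Partial ionisation of the activated benzylic alcohol would erode ee, and elimination would give a styrene. The fallback forms the aryl–O bond instead of the C2–O bond, so the stereocentre is never touched (retention); it sets out from 4 and comes back at 10.
- Ketone 4 is condensed (KOH, EtOH, rt) with purchased 2-bromo-3,4-dimethoxybenzaldehyde F4. This passes through the aldol adduct 3-(2-bromo-3,4-dimethoxyphenyl)-3-hydroxy-1-(3,4,5-trimethoxyphenyl)propan-1-one F5 (not isolated) and gives (E)-3-(2-bromo-3,4-dimethoxyphenyl)-1-(3,4,5-trimethoxyphenyl)prop-2-en-1-one F6.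
- The alkene alone is hydrogenated (H2, RhCl(PPh3)3, benzene/EtOH, aryl bromide untouched) to 3-(2-bromo-3,4-dimethoxyphenyl)-1-(3,4,5-trimethoxyphenyl)propan-1-one F7.
- Transfer hydrogenation with the enantiomeric catalyst (RuCl(p-cymene)[(S,S)-TsDPEN], HCO2H/Et3N) gives (1S)-3-(2-bromo-3,4-dimethoxyphenyl)-1-(3,4,5-trimethoxyphenyl)propan-1-ol F8.
- Pd-catalysed intramolecular C–O coupling (Pd(OAc)2 3 mol%, 2-(di-tert-butylphosphino)-1,1'-binaphthyl, Cs2CO3, toluene, 70 °C) closes the pyran ring with retention and gives 10.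

## Further compounds

F1 | step 4 | (1R)-3-[2-(benzyloxy)-3,4-dimethoxyphenyl]-1-(3,4,5-trimethoxyphenyl)propan-1-ol | COc1cc([C@H](O)CCc2ccc(OC)c(OC)c2OCc3ccccc3)cc(OC)c1OC
F2 | step 5 | 3-[2-(tert-butyldimethylsilyloxy)-3,4-dimethoxyphenyl]-1-(3,4,5-trimethoxyphenyl)propan-1-one | COc1cc(C(=O)CCc2ccc(OC)c(OC)c2O[Si](C)(C)C(C)(C)C)cc(OC)c1OC
F3 | step 5 | (1R)-3-[2-(tert-butyldimethylsilyloxy)-3,4-dimethoxyphenyl]-1-(3,4,5-trimethoxyphenyl)propan-1-ol | COc1cc([C@H](O)CCc2ccc(OC)c(OC)c2O[Si](C)(C)C(C)(C)C)cc(OC)c1OC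
F4 | step 6 | 2-bromo-3,4-dimethoxybenzaldehyde (purchased) | COc1ccc(C=O)c(Br)c1OC
F5 | step 6 | 3-(2-bromo-3,4-dimethoxyphenyl)-3-hydroxy-1-(3,4,5-trimethoxyphenyl)propan-1-one (racemic aldol adduct, not isolated) | COc1cc(C(=O)CC(O)c2ccc(OC)c(OC)c2Br)cc(OC)c1OC
F6 | step 6 | (E)-3-(2-bromo-3,4-dimethoxyphenyl)-1-(3,4,5-trimethoxyphenyl)prop-2-en-1-one | COc1cc(C(=O)/C=C/c2ccc(OC)c(OC)c2Br)cc(OC)c1OC
F7 | step 6 | 3-(2-bromo-3,4-dimethoxyphenyl)-1-(3,4,5-trimethoxyphenyl)propan-1-one | COc1cc(C(=O)CCc2ccc(OC)c(OC)c2Br)cc(OC)c1OC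
F8 | step 6 | (1S)-3-(2-bromo-3,4-dimethoxyphenyl)-1-(3,4,5-trimethoxyphenyl)propan-1-ol | COc1cc([C@@H](O)CCc2ccc(OC)c(OC)c2Br)cc(OC)c1OC
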